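**Retrosynthetic overview**
- The last bond made is C1'–C(carbinol): an anti-selective, catalyst-controlled allylboration of a ring B bromohydrin enal with an achiral ring A allylboronate sets both ring-A-side stereocentres at once.
- The key step is on ring B: a syn oxybromination of the limonene ring alkene forms the tertiary C–O bond and the equatorial C–Br bond together (Br and OH cis, both cis to the side chain).
- The enal comes from (S)-limonene by hydroformylation and α,β-dehydrogenation; ring B is bought from the chiral pool, not built.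
- Ring A is the only ring constructed: Diels–Alder reaction of 4-methylpenta-1,3-diene with a nitroacrylate, loss of HNO2, ester reduction, allylic borylation.

Assumption: methyl (E)-3-nitroacrylate and (S)-(−)-limonene are taken as purchasable; the nitroacrylate can otherwise be made in two operations from methyl acrylate.

**Step 1**
Reactants: 1 4-methylpenta-1,3-diene; 2 methyl (2E)-3-nitroprop-2-enoate
Product: 4 methyl 3,3-dimethylcyclohexa-1,4-diene-1-carboxylate, via nitro cycloadduct 3 (not isolated)
Conditions: PhMe, 60 °C (excess 1); then DBU, THF, 0 °C → rt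
Reagents that add atoms: none
Why: In this Diels–Alder reaction the nitro group outranks the ester as director, so the nitro-bearing carbon bonds to the CMe2 terminus and the ester-bearing carbon to the CH2 terminus, and DBU then expels nitrite (E1cB loss of HNO2) to leave the ester on the alkene carbon meta to the quaternary carbon, a regiochemistry a propiolate would not give; no stereocentre remains.

**Step 2**
Reactants: 4 methyl 3,3-dimethylcyclohexa-1,4-diene-1-carboxylate
Product: 5 (3,3-dimethylcyclohexa-1,4-dien-1-yl)methanol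
Conditions: iBu2AlH (2.2 equiv), CH2Cl2, −78 °C; Rochelle salt work-up
Reagents that add atoms: none
Why: Hydride reduction of the conjugated ester goes 1,2 to the allylic alcohol and leaves the skipped diene alone (ester reduction).

**Step 3**
Reactants: 5 (3,3-dimethylcyclohexa-1,4-dien-1-yl)methanol
Product: 6 2-[(3,3-dimethylcyclohexa-1,4-dien-1-yl)methyl]-4,4,5,5-tetramethyl-1,3,2-dioxaborolane
Conditions: B2pin2 (1.2 equiv), Pd(MeCN)4(BF4)2 (5 mol %), TsOH·H2O (5 mol %), DMSO/MeOH, 50 °C
Reagents that add atoms: bis(pinacolato)diboron, CC1(C)OB(OC1(C)C)B1OC(C)(C)C(C)(C)O1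
Why: Palladium-catalysed borylation of the allylic alcohol runs through an allyl-palladium species that takes boron at the unhindered primary terminus, giving the linear allylboronate with the ring alkene kept (Miyaura-type allylic borylation).

**Step 4**
Reactants: 7 (S)-(−)-limonene, (4S)-1-methyl-4-(prop-1-en-2-yl)cyclohex-1-ene
Product: 8 3-[(1S)-4-methylcyclohex-3-en-1-yl]butanal (1:1 epimers at C3)
Conditions: Rh(acac)(CO)2 (0.5 mol %), PPh3, CO/H2 (1:1, 40 bar), PhMe, 90 °C
Reagents that add atoms: carbon monoxide, [C-]#[O+]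
Why: Rhodium-catalysed hydroformylation adds H and CHO anti-Markovnikov to the 1,1-disubstituted isopropenyl alkene only, the trisubstituted ring alkene being inert; the ring stereocentre is untouched and the new side-chain centre is erased in step 5.

**Step 5**
Reactants: 8 3-[(1S)-4-methylcyclohex-3-en-1-yl]butanal
Product: 9 (2E)-3-[(1S)-4-methylcyclohex-3-en-1-yl]but-2-enal
Conditions: 2-iodoxybenzoic acid (IBX, 1.5 equiv), DMSO/fluorobenzene, 65 °C; chromatography
Reagents that add atoms: none
Why: IBX dehydrogenates the aldehyde α,β through its enol (IBX-mediated dehydrogenation), the single β-hydrogen forcing the trisubstituted enal, whose E isomer (formyl trans to the ring) is favoured and is separated from the minor Z isomer, the temperature being held at 65 °C to avoid γ-enolisation at the ring stereocentre.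

**Step 6**
Reactants: 9 (2E)-3-[(1S)-4-methylcyclohex-3-en-1-yl]but-2-enal
Product: 12 (2E)-3-[(1S,3S,4R)-3-bromo-4-hydroxy-4-methylcyclohexyl]but-2-enal, via selenide 10 (not isolated), via bromo trifluoroacetate 11 (not isolated)
Conditions: PhSeSePh (10 mol %), NBS (1.15 equiv, added over 4 h), CF3CO2H (2 equiv), CF3CO2Na (2 equiv), MeCN, −20 °C, dark; then Et3N (0.2 equiv), MeOH, 0 °C
Reagents that add atoms: N-bromosuccinimide, O=C1CCC(=O)N1Br; trifluoroacetic acid, OC(=O)C(F)(F)F
Why: Proposed new method: PhSeBr formed in situ from the diselenide and NBS adds to the ring alkene as a seleniranium ion that trifluoroacetate opens at the tertiary carbon in the trans-diaxial (Fürst–Plattner) sense, placing C–O axial and cis to the side chain and C–Se axial on the other face (selenide 10); NBS then oxidises the divalent selenium of 10 to a tetravalent bromoselenonium whose C–Se bond is displaced by bromide with inversion, so Br ends equatorial and syn to oxygen (1R,2S on ring B) while PhSeBr is returned, the poorly participating trifluoroacetate suppressing epoxide or dioxolanylium formation and slow NBS addition ensuring the oxidant meets the selenide and not the alkene, and mild methanolysis frees the tertiary alcohol; the closest known reactions are the diselenide-catalysed syn-dichlorination of alkenes and the stoichiometric bromine-induced substitution of alkyl phenyl selenides by bromide with inversion.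

**Step 7**
Reactants: 6 2-[(3,3-dimethylcyclohexa-1,4-dien-1-yl)methyl]-4,4,5,5-tetramethyl-1,3,2-dioxaborolane; 12 (2E)-3-[(1S,3S,4R)-3-bromo-4-hydroxy-4-methylcyclohexyl]but-2-enal
Product: 13 (1R,2E)-3-[(1S,3S,4R)-3-bromo-4-hydroxy-4-methylcyclohexyl]-1-[(1R)-2,2-dimethyl-6-methylidenecyclohex-3-en-1-yl]but-2-en-1-ol
Conditions: (S)-TRIP phosphoric acid (5 mol %), 4 Å MS, PhMe, −30 °C → rt; aq. NaHCO3
Reagents that add atoms: none
Why: Chiral phosphoric acid-catalysed allylboration through a closed chair (Zimmerman–Traxler) transition state, in which (S)-TRIP (the antipode of the catalyst that delivers allyl groups to the Re face) directs attack to the Si face of the aldehyde to give the (R)-carbinol, the ring-enforced E-type geometry at the γ-carbon puts the quaternary carbon equatorial to give the anti relationship, that is (R) at the ring A carbon, and the allylic transposition creates the exocyclic methylene.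

**Compound list**
1 | 4-methylpenta-1,3-diene | CC(C)=CC=C | starting material
2 | methyl (2E)-3-nitroprop-2-enoate | COC(=O)/C=C/[N+](=O)[O-] | starting material
3 | methyl trans-5,5-dimethyl-6-nitrocyclohex-3-ene-1-carboxylate (racemic, one enantiomer drawn) | COC(=O)[C@@H]1CC=CC(C)(C)[C@H]1[N+](=O)[O-] | intermediate
4 | methyl 3,3-dimethylcyclohexa-1,4-diene-1-carboxylate | COC(=O)C1=CC(C)(C)C=CC1 | intermediate
5 | (3,3-dimethylcyclohexa-1,4-dien-1-yl)methanol | OCC1=CC(C)(C)C=CC1 | intermediate
6 | 2-[(3,3-dimethylcyclohexa-1,4-dien-1-yl)methyl]-4,4,5,5-tetramethyl-1,3,2-dioxaborolane | CC1(C)C=CCC(CB2OC(C)(C)C(C)(C)O2)=C1 | intermediate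
7 | (S)-(−)-limonene, (4S)-1-methyl-4-(prop-1-en-2-yl)cyclohex-1-ene | C=C(C)[C@H]1CCC(C)=CC1 | starting material
8 | 3-[(1S)-4-methylcyclohex-3-en-1-yl]butanal (both C3 epimers) | O=CCC(C)[C@H]1CCC(C)=CC1 | intermediate
9 | (2E)-3-[(1S)-4-methylcyclohex-3-en-1-yl]but-2-enal | O=C/C=C(\C)[C@H]1CCC(C)=CC1 | intermediate
10 | (1R,2R,4S)-1-methyl-4-[(2E)-4-oxobut-2-en-2-yl]-2-(phenylselanyl)cyclohexyl trifluoroacetate | O=C/C=C(\C)[C@H]1CC[C@@](C)(OC(=O)C(F)(F)F)[C@H]([Se]c2ccccc2)C1 | intermediate
11 | (1R,2S,4S)-2-bromo-1-methyl-4-[(2E)-4-oxobut-2-en-2-yl]cyclohexyl trifluoroacetate | O=C/C=C(\C)[C@H]1CC[C@@](C)(OC(=O)C(F)(F)F)[C@@H](Br)C1 | intermediate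
12 | (2E)-3-[(1S,3S,4R)-3-bromo-4-hydroxy-4-methylcyclohexyl]but-2-enal | O=C/C=C(\C)[C@H]1CC[C@@](C)(O)[C@@H](Br)C1 | intermediate
13 | (1R,2E)-3-[(1S,3S,4R)-3-bromo-4-hydroxy-4-methylcyclohexyl]-1-[(1R)-2,2-dimethyl-6-methylidenecyclohex-3-en-1-yl]but-2-en-1-ol | C=C1CC=CC(C)(C)[C@@H]1[C@H](O)/C=C(\C)[C@H]1CC[C@@](C)(O)[C@@H](Br)C1 | target

**Totals**
Total step count: 7. Longest linear sequence: 4 steps (7 → 8 → 9 → 12 → 13, or 1 + 2 → 4 → 5 → 6 → 13).

**Three steps most likely to fail**

Step 6 (the proposed new method). The risks are direct anti-bromination of the alkene by NBS, elimination from the tetravalent selenium intermediate, and a slow displacement next to the fully substituted carbon. The fallback uses known chemistry, sets out from 9 and comes back at 12. Epoxidation with mCPBA/NaHCO3 (CH2Cl2, 0 °C) gives the epoxide mixture (2E)-3-[(3S)-6-methyl-7-oxabicyclo[4.1.0]heptan-3-yl]but-2-enal F1. Dilute HClO4 in THF/H2O opens both epoxides diaxially to the single trans-diol (2E)-3-[(1S,3R,4R)-3,4-dihydroxy-4-methylcyclohexyl]but-2-enal F2. SOCl2/Et3N gives the trans-fused cyclic sulfite (2E)-3-[(3aR,5S,7aR)-7a-methyl-2-oxidohexahydro-1,3,2-benzodioxathiol-5-yl]but-2-enal F3. Brief oxidation with RuCl3 (cat.)/NaIO4 at 0 °C gives the cyclic sulfate (2E)-3-[(3aR,5S,7aR)-7a-methyl-2,2-dioxidohexahydro-1,3,2-benzodioxathiol-5-yl]but-2-enal F4. LiBr in THF opens it at the secondary carbon with inversion to lithium (1R,2S,4S)-2-bromo-1-methyl-4-[(2E)-4-oxobut-2-en-2-yl]cyclohexyl sulfate F5. Catalytic H2SO4 with a little water in THF then hydrolyses the sulfate monoester to 12.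

Step 7 (allylboration). The γ-carbon of 6 is flanked by a quaternary carbon, so the pinacol boronate may react too slowly or with eroded selectivity. The fallback switches to stoichiometric reagent control with a far more reactive allylborane; it sets out from 5 (and uses 12) and comes back at 13. PBr3 (Et2O, 0 °C) gives 1-(bromomethyl)-3,3-dimethylcyclohexa-1,4-diene F6. Mg (Et2O, 0 °C, high dilution) gives [(3,3-dimethylcyclohexa-1,4-dien-1-yl)methyl]magnesium bromide F7. (−)-Ipc2BOMe (the reagent from (+)-α-pinene, −78 °C → rt) gives [(3,3-dimethylcyclohexa-1,4-dien-1-yl)methyl]bis[(1R,2S,3R,5R)-isopinocampheyl]borane F8. Two equivalents of this borane (the free hydroxyl of 12 consumes some) add to 12 in Et2O at −78 °C through the same chair, with Si-face attack set by the isopinocampheyl groups. NaBO3·4H2O work-up releases 13.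

Step 1 (Diels–Alder reaction). The cis-methyl group of diene 1 disfavours the s-cis conformer, so the cycloaddition may be slow or lose out to polymerisation of 2. The fallback builds ring A by olefination and ring-closing metathesis; it sets out from none of the numbered compounds (commercial methyl (triphenylphosphoranylidene)acetate, allyl bromide and 2,2-dimethylbut-3-enal replace 1 and 2) and comes back at 4. Allylation of the ylide with allyl bromide gives (1-methoxy-1-oxopent-4-en-2-yl)triphenylphosphonium bromide F9. Aqueous NaOH gives methyl 2-(triphenyl-λ5-phosphanylidene)pent-4-enoate F10. Wittig reaction with 2,2-dimethylbut-3-enal (PhMe, reflux) gives the E triene ester methyl (2E)-4,4-dimethyl-2-(prop-2-en-1-yl)hexa-2,5-dienoate F11, in which the two vinyl-bearing arms are cis. Second-generation Grubbs catalyst (CH2Cl2, 40 °C) closes ring A to 4.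

**Further compounds**
F1 | step 6 | (2E)-3-[(3S)-6-methyl-7-oxabicyclo[4.1.0]heptan-3-yl]but-2-enal (both epoxide diastereomers) | O=C/C=C(\C)[C@H]1CCC2(C)OC2C1
F2 | step 6 | (2E)-3-[(1S,3R,4R)-3,4-dihydroxy-4-methylcyclohexyl]but-2-enal | O=C/C=C(\C)[C@H]1CC[C@@](C)(O)[C@H](O)C1
F3 | step 6 | (2E)-3-[(3aR,5S,7aR)-7a-methyl-2-oxidohexahydro-1,3,2-benzodioxathiol-5-yl]but-2-enal (both sulfur epimers) | O=C/C=C(\C)[C@H]1CC[C@@]2(C)OS(=O)O[C@@H]2C1
F4 | step 6 | (2E)-3-[(3aR,5S,7aR)-7a-methyl-2,2-dioxidohexahydro-1,3,2-benzodioxathiol-5-yl]but-2-enal | O=C/C=C(\C)[C@H]1CC[C@@]2(C)OS(=O)(=O)O[C@@H]2C1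
F5 | step 6 | lithium (1R,2S,4S)-2-bromo-1-methyl-4-[(2E)-4-oxobut-2-en-2-yl]cyclohexyl sulfate | O=C/C=C(\C)[C@H]1CC[C@@](C)(OS(=O)(=O)[O-])[C@@H](Br)C1.[Li+]
F6 | step 7 | 1-(bromomethyl)-3,3-dimethylcyclohexa-1,4-diene | BrCC1=CC(C)(C)C=CC1
F7 | step 7 | [(3,3-dimethylcyclohexa-1,4-dien-1-yl)methyl]magnesium bromide | Br[Mg]CC1=CC(C)(C)C=CC1
F8 | step 7 | [(3,3-dimethylcyclohexa-1,4-dien-1-yl)methyl]bis[(1R,2S,3R,5R)-2,6,6-trimethylbicyclo[3.1.1]heptan-3-yl]borane | CC1(C)C=CCC(CB([C@@H]2C[C@@H]3C[C@@H](C3(C)C)[C@H]2C)[C@@H]2C[C@@H]3C[C@@H](C3(C)C)[C@H]2C)=C1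
F9 | step 1 | (1-methoxy-1-oxopent-4-en-2-yl)triphenylphosphonium bromide | COC(=O)C(CC=C)[P+](c1ccccc1)(c1ccccc1)c1ccccc1.[Br-]
F10 | step 1 | methyl 2-(triphenyl-λ5-phosphanylidene)pent-4-enoate | COC(=O)C(CC=C)=P(c1ccccc1)(c1ccccc1)c1ccccc1
F11 | step 1 | methyl (2E)-4,4-dimethyl-2-(prop-2-en-1-yl)hexa-2,5-dienoate | COC(=O)/C(CC=C)=C/C(C)(C)C=C
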